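**Retrosynthetic overview**
- Target 16 is (2S)-5-hydroxy-6,7-dimethoxyflavanone 12 carrying a 2-hydroxy-5-methoxybenzyl group on C8, the last free carbon of ring A. The C8–CH2 bond is cut last (Friedel–Crafts benzylation with salicyl alcohol 14), and 12 comes from catechol 11 by methylating the non-chelated C6 hydroxyl.
- Feature used: C5 and C6 of ring A carry neighbouring oxygens, so ring A can be written as a 5,6-o-quinone. In that quinone C8a is the β-carbon of both the C5 carbonyl and the C4 ketone, and the C2 hydroxyl can add there.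
- Key disconnection: O1–C8a of ring C, leading back to the open-chain catechol β-hydroxy ketone 8. Ring C is the only ring formed in the route; ring A, ring B and the benzyl arene are bought.
- 8 comes from the C3–C4 bond: the dithiane anion of protected 2,3-dihydroxy-4-methoxybenzaldehyde opens (R)-styrene oxide at CH2, which supplies C2 with its configuration.

Key step: step 6

Remark: the SMILES is read as the (2S)-flavanone; flavanone numbering (O1, C2–C4, C4a, C5–C8, C8a) is used for these atoms in every intermediate, also before ring C exists.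

**Route**

Step 1
Reactants: 1 2,3-dihydroxy-4-methoxybenzaldehyde
Product: 2 2-(2,3-dihydroxy-4-methoxyphenyl)-1,3-dithiane
Conditions: HS(CH2)3SH (1.1 equiv), BF3·OEt2 (0.2 equiv), CH2Cl2, 0 °C → rt
Reagents that add atoms: propane-1,3-dithiol, SCCCS
Why: Lewis-acid-catalysed dithioacetalisation of the aldehyde (first half of a Corey–Seebach umpolung) should proceed with the phenols free, since the dithiol does not touch them.

Step 2
Reactants: 2 2-(2,3-dihydroxy-4-methoxyphenyl)-1,3-dithiane
Product: 3 2-[2,3-bis(tert-butyldimethylsilyloxy)-4-methoxyphenyl]-1,3-dithiane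
Conditions: TBSCl (2.6 equiv), imidazole (5 equiv), DMF, rt → 40 °C
Reagents that add atoms: tert-butyldimethylsilyl chloride, CC(C)(C)[Si](C)(C)Cl
Why: Imidazole-promoted O-silylation caps both phenols so that the dithiane C2–H is the only acidic hydrogen left for step 3, and TBS can later be removed by buffered fluoride, which a β-hydroxy ketone tolerates.

Step 3
Reactants: 3 2-[2,3-bis(tert-butyldimethylsilyloxy)-4-methoxyphenyl]-1,3-dithiane; 4 (R)-styrene oxide
Product: 6 (1S)-2-{2-[2,3-bis(tert-butyldimethylsilyloxy)-4-methoxyphenyl]-1,3-dithian-2-yl}-1-phenylethan-1-ol, via lithiated dithiane 5 (not isolated)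
Conditions: n-BuLi, THF, −78 → −30 °C; then 4, −30 °C → rt; aq. NH4Cl
Reagents that add atoms: none
Why: Corey–Seebach alkylation: the 2-aryl-2-lithiodithiane 5 should open the epoxide by SN2 attack at the unsubstituted CH2, so the benzylic C–O bond of 4 is not involved and the carbinol centre keeps its geometry, the descriptor changing from R to S only because the CIP ranking of CH2 and phenyl is reversed.

Step 4
Reactants: 6 (1S)-2-{2-[2,3-bis(tert-butyldimethylsilyloxy)-4-methoxyphenyl]-1,3-dithian-2-yl}-1-phenylethan-1-ol
Product: 7 (3S)-1-[2,3-bis(tert-butyldimethylsilyloxy)-4-methoxyphenyl]-3-hydroxy-3-phenylpropan-1-one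
Conditions: MeI (excess), CaCO3, MeCN/H2O (4:1), 40 °C
Reagents that add atoms: water, O
Why: Alkylative dithiane hydrolysis (S-methylation, opening to a thionium ion, capture by water) under CaCO3 buffering should unmask the aryl ketone without an electrophilic halogen source that could attack the electron-rich ring and without acid or base that could dehydrate the β-hydroxy ketone.

Step 5
Reactants: 7 (3S)-1-[2,3-bis(tert-butyldimethylsilyloxy)-4-methoxyphenyl]-3-hydroxy-3-phenylpropan-1-one
Product: 8 (3S)-1-(2,3-dihydroxy-4-methoxyphenyl)-3-hydroxy-3-phenylpropan-1-one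
Conditions: TBAF (2.5 equiv), AcOH (3 equiv), THF, 0 °C
Reagents that add atoms: none
Why: Fluoride cleavage of the two aryl silyl ethers, buffered with acetic acid so that no phenoxide or enolate persists, should free the catechol without retro-aldol cleavage or elimination to the chalcone.

Step 6
Reactants: 8 (3S)-1-(2,3-dihydroxy-4-methoxyphenyl)-3-hydroxy-3-phenylpropan-1-one
Product: 11 (2S)-5,6-dihydroxy-7-methoxyflavanone, via acyl o-quinone 9 (not isolated), via flavanone 5,6-quinone 10 (not isolated)
Conditions: Ag2O (2.5 equiv), Na2SO4, CH2Cl2 (0.002 M), 0 °C → rt, dark; filter; then aq. Na2S2O4, EtOAc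
Reagents that add atoms: none
Why: Proposed new method: Ag2O takes two electrons and two protons from the catechol of 8 to give the 3-acyl-o-quinone 9, in which the ring CH ortho to the acyl group (the future C8a) is the β-carbon of both the quinone carbonyl at the future C5 and the side-chain ketone (future C4); the secondary hydroxyl adds there (oxa-Michael) and the adduct enolises, losing the C8a hydrogen, to the aromatic catechol 11. Since 11 carries a further oxygen donor para to its C6 hydroxyl it is expected to be oxidised more easily than 8, so excess Ag2O is used to carry all material on to the flavanone quinone 10, which aqueous Na2S2O4 reduces back to 11 in the work-up. The closest known reaction types are the ring closure of aminoethyl-o-quinones to indolines (aminochrome formation) and the 1,4-addition of methanol to o-quinones formed by oxidising catechols in methanol; an intramolecular alcohol addition that closes a chroman-4-one has not been shown. Ring C closes 6-endo-trig through the O1–C8a bond alone. No stereocentre is formed, and C2 keeps the configuration brought in with epoxide 4 because its C–O bond is never broken. The step needs attack at C8a and not at C8, and cyclisation faster than quinone dimerisation, hydration or dehydration of the β-hydroxy ketone: the four-atom tether reaches only C8a in a six-membered ring, C8a is activated by two carbonyls whereas C8 is damped by the C7 methoxy group, and high dilution in a dry, aprotic, near-neutral medium keeps the bimolecular and elimination pathways slow.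

Step 7
Reactants: 11 (2S)-5,6-dihydroxy-7-methoxyflavanone
Product: 12 (2S)-5-hydroxy-6,7-dimethoxyflavanone
Conditions: CH2N2, Et2O/MeOH, 0 °C
Reagents that add atoms: diazomethane, C=[N+]=[N-]
Why: O-Methylation of a phenol by diazomethane should be fast for the free C6 hydroxyl and very slow for the C5 hydroxyl, which is held in a hydrogen bond to the C4 carbonyl; no base is present, so ring C stays closed and C2 is not epimerised.

Step 8
Reactants: 13 2-hydroxy-5-methoxybenzaldehyde
Product: 14 2-(hydroxymethyl)-4-methoxyphenol
Conditions: NaBH4, MeOH, 0 °C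
Reagents that add atoms: none
Why: Borohydride reduction of the aryl aldehyde gives the salicyl alcohol that serves as o-quinone methide precursor.

Step 9
Reactants: 12 (2S)-5-hydroxy-6,7-dimethoxyflavanone; 14 2-(hydroxymethyl)-4-methoxyphenol
Product: 16 (2S)-5-hydroxy-8-(2-hydroxy-5-methoxybenzyl)-6,7-dimethoxyflavanone, via o-quinone methide 15 (not isolated)
Conditions: 14 (2 equiv, slow addition), CF3CO2H/CH2Cl2 (1:9), 0 °C → rt
Reagents that add atoms: none
Why: Acid-promoted Friedel–Crafts benzylation: 14 loses water to the o-quinone methide 15 (present in acid as its O-protonated benzylic cation), which should be attacked by C8, the only unsubstituted carbon of ring A, para to the C5 hydroxyl and ortho to O1 and the C7 methoxy group; no hydride source is present, so the C4 ketone is not at risk, and the acidic medium does not open ring C.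

**Compound list**

1 | 2,3-dihydroxy-4-methoxybenzaldehyde | COc1ccc(C=O)c(O)c1O | starting material
2 | 2-(2,3-dihydroxy-4-methoxyphenyl)-1,3-dithiane | COc1ccc(C2SCCCS2)c(O)c1O | intermediate
3 | 2-[2,3-bis(tert-butyldimethylsilyloxy)-4-methoxyphenyl]-1,3-dithiane | COc1ccc(C2SCCCS2)c(O[Si](C)(C)C(C)(C)C)c1O[Si](C)(C)C(C)(C)C | intermediate
4 | (R)-styrene oxide | O1[C@H](c2ccccc2)C1 | starting material
5 | 2-[2,3-bis(tert-butyldimethylsilyloxy)-4-methoxyphenyl]-2-lithio-1,3-dithiane | [Li]C1(c2ccc(OC)c(O[Si](C)(C)C(C)(C)C)c2O[Si](C)(C)C(C)(C)C)SCCCS1 | intermediate (not isolated)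
6 | (1S)-2-{2-[2,3-bis(tert-butyldimethylsilyloxy)-4-methoxyphenyl]-1,3-dithian-2-yl}-1-phenylethan-1-ol | COc1ccc(C2(C[C@H](O)c3ccccc3)SCCCS2)c(O[Si](C)(C)C(C)(C)C)c1O[Si](C)(C)C(C)(C)C | intermediate
7 | (3S)-1-[2,3-bis(tert-butyldimethylsilyloxy)-4-methoxyphenyl]-3-hydroxy-3-phenylpropan-1-one | COc1ccc(C(=O)C[C@H](O)c2ccccc2)c(O[Si](C)(C)C(C)(C)C)c1O[Si](C)(C)C(C)(C)C | intermediate
8 | (3S)-1-(2,3-dihydroxy-4-methoxyphenyl)-3-hydroxy-3-phenylpropan-1-one | COc1ccc(C(=O)C[C@H](O)c2ccccc2)c(O)c1O | intermediate
9 | 3-[(3S)-3-hydroxy-3-phenylpropanoyl]-6-methoxycyclohexa-3,5-diene-1,2-dione | COC1=CC=C(C(=O)C[C@H](O)c2ccccc2)C(=O)C1=O | intermediate (not isolated)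
10 | (2S)-7-methoxy-2-phenyl-2,3-dihydro-4H-chromene-4,5,6-trione | COC1=CC2=C(C(=O)C[C@@H](c3ccccc3)O2)C(=O)C1=O | intermediate (not isolated)
11 | (2S)-5,6-dihydroxy-7-methoxyflavanone | COc1cc2O[C@H](c3ccccc3)CC(=O)c2c(O)c1O | intermediate
12 | (2S)-5-hydroxy-6,7-dimethoxyflavanone | COc1cc2O[C@H](c3ccccc3)CC(=O)c2c(O)c1OC | intermediate
13 | 2-hydroxy-5-methoxybenzaldehyde | COc1ccc(O)c(C=O)c1 | starting material
14 | 2-(hydroxymethyl)-4-methoxyphenol | COc1ccc(O)c(CO)c1 | intermediate
15 | 4-methoxy-6-methylidenecyclohexa-2,4-dien-1-one | COC1=CC(=C)C(=O)C=C1 | intermediate (not isolated)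
16 | (2S)-5-hydroxy-8-(2-hydroxy-5-methoxybenzyl)-6,7-dimethoxyflavanone | COc1ccc(O)c(Cc2c(OC)c(OC)c(O)c3c2O[C@H](c2ccccc2)CC3=O)c1 | target

**Step count**
Total steps: 9. Longest linear sequence: 8 (steps 1–7 and 9).

**Steps most likely to fail**

1. Step 6. The quinone may be lost to dimerisation, to hydration by the water formed in the oxidation, or to reversible hemiketal formation at the quinone carbonyl next to the acyl group, before the hydroxyl adds to C8a. The over-oxidised flavanone quinone may also isomerise towards the flavone, with loss of C2, before it is reduced.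
Fallback (known chemistry): the flavanone is made without any catechol oxidation. This path does not branch from a numbered compound, because none before 11 carries the C8a oxygen; it sets out from commercial 1-(6-hydroxy-2,3,4-trimethoxyphenyl)ethan-1-one (CC(=O)c1c(O)cc(OC)c(OC)c1OC) and comes back to the route at 12, after which steps 8 and 9 are used unchanged. Condensation with DMF dimethyl acetal should give (E)-3-(dimethylamino)-1-(6-hydroxy-2,3,4-trimethoxyphenyl)prop-2-en-1-one F1. Acid (HCl, CH2Cl2) should close it to 5,6,7-trimethoxy-4H-chromen-4-one F2 with loss of dimethylamine. Asymmetric conjugate addition of phenylboronic acid (Pd(OCOCF3)2, t-BuPyOx, NH4PF6, H2O, ClCH2CH2Cl, 60 °C; the ligand antipode that gives the 2S product) should give (2S)-5,6,7-trimethoxyflavanone F3. BCl3 (CH2Cl2, −78 → 0 °C) should remove only the methyl group on the C5 oxygen, which chelates boron together with the C4 carbonyl, to give 12.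

2. Step 9. The quinone methide may be consumed by the electron-rich phenol ring of 14 itself or of the product (oligomers), or by O-benzylation, faster than by C8, which is slowed by the C4 carbonyl.
Fallback: the C8–CH2 bond is made by cross-coupling instead of electrophilic substitution; the path sets out from 12 and 13 and comes back at 16. NIS (DMF, rt) should iodinate 12 at its only free ring A position to give (2S)-5-hydroxy-8-iodo-6,7-dimethoxyflavanone F4. In parallel 13 is O-benzylated (BnBr, K2CO3) to 2-(benzyloxy)-5-methoxybenzaldehyde F5, reduced (NaBH4) to [2-(benzyloxy)-5-methoxyphenyl]methanol F6, converted with SOCl2 into 1-(benzyloxy)-2-(chloromethyl)-4-methoxybenzene F7, and inserted with Zn dust/LiCl in THF to give [2-(benzyloxy)-5-methoxybenzyl]zinc chloride F8. Negishi coupling of F4 with excess F8 (Pd(OAc)2, SPhos, THF, rt; one equivalent of F8 is spent on the C5 hydroxyl) should give (2S)-8-[2-(benzyloxy)-5-methoxybenzyl]-5-hydroxy-6,7-dimethoxyflavanone F9. Hydrogenolysis (H2, Pd/C, EtOAc) then frees the phenol to give 16.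

3. Step 3. The hindered, sulfur-stabilised carbanion may open the epoxide only slowly, and silyl transfer from the ortho oxygen to the carbanion or to the new alkoxide may compete. Transfer to oxygen is harmless, since step 5 removes every silyl group; transfer to carbon is not.
Fallback: the C2–C3 bond is formed by an enantioselective aldol reaction instead of the C3–C4 bond by epoxide opening; the path sets out from 1 and comes back at 7. Silylation of 1 (TBSCl, imidazole, DMF) gives 2,3-bis(tert-butyldimethylsilyloxy)-4-methoxybenzaldehyde F10. MeMgBr gives 1-[2,3-bis(tert-butyldimethylsilyloxy)-4-methoxyphenyl]ethan-1-ol F11, and Dess–Martin oxidation gives 1-[2,3-bis(tert-butyldimethylsilyloxy)-4-methoxyphenyl]ethan-1-one F12. TMSOTf/Et3N converts this into tert-butyl-dimethyl silyl-protected 1-aryl-1-(trimethylsilyloxy)ethene F13. A Lewis-base-catalysed Mukaiyama aldol addition of F13 to benzaldehyde (SiCl4, chiral bisphosphoramide catalyst, iPr2NEt, CH2Cl2, −78 °C) should give 7 after aqueous work-up. The catalyst antipode that leads to the S carbinol would be fixed in a trial run, and the enantiomeric purity raised by crystallisation of 7 or 8 if needed.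

**Further compounds**

F1 | step 6 | (E)-3-(dimethylamino)-1-(6-hydroxy-2,3,4-trimethoxyphenyl)prop-2-en-1-one | CN(C)/C=C/C(=O)c1c(O)cc(OC)c(OC)c1OC
F2 | step 6 | 5,6,7-trimethoxy-4H-chromen-4-one | COc1cc2occc(=O)c2c(OC)c1OC
F3 | step 6 | (2S)-5,6,7-trimethoxyflavanone | COc1cc2O[C@H](c3ccccc3)CC(=O)c2c(OC)c1OC
F4 | step 9 | (2S)-5-hydroxy-8-iodo-6,7-dimethoxyflavanone | COc1c(I)c2O[C@H](c3ccccc3)CC(=O)c2c(O)c1OC
F5 | step 9 | 2-(benzyloxy)-5-methoxybenzaldehyde | COc1ccc(OCc2ccccc2)c(C=O)c1
F6 | step 9 | [2-(benzyloxy)-5-methoxyphenyl]methanol | COc1ccc(OCc2ccccc2)c(CO)c1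
F7 | step 9 | 1-(benzyloxy)-2-(chloromethyl)-4-methoxybenzene | COc1ccc(OCc2ccccc2)c(CCl)c1
F8 | step 9 | [2-(benzyloxy)-5-methoxybenzyl]zinc chloride | COc1ccc(OCc2ccccc2)c(C[Zn]Cl)c1
F9 | step 9 | (2S)-8-[2-(benzyloxy)-5-methoxybenzyl]-5-hydroxy-6,7-dimethoxyflavanone | COc1ccc(OCc2ccccc2)c(Cc2c(OC)c(OC)c(O)c3c2O[C@H](c2ccccc2)CC3=O)c1
F10 | step 3 | 2,3-bis(tert-butyldimethylsilyloxy)-4-methoxybenzaldehyde | COc1ccc(C=O)c(O[Si](C)(C)C(C)(C)C)c1O[Si](C)(C)C(C)(C)C
F11 | step 3 | 1-[2,3-bis(tert-butyldimethylsilyloxy)-4-methoxyphenyl]ethan-1-ol (racemic) | COc1ccc(C(C)O)c(O[Si](C)(C)C(C)(C)C)c1O[Si](C)(C)C(C)(C)C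
F12 | step 3 | 1-[2,3-bis(tert-butyldimethylsilyloxy)-4-methoxyphenyl]ethan-1-one | COc1ccc(C(C)=O)c(O[Si](C)(C)C(C)(C)C)c1O[Si](C)(C)C(C)(C)C
F13 | step 3 | {1-[2,3-bis(tert-butyldimethylsilyloxy)-4-methoxyphenyl]ethenyloxy}trimethylsilane | C=C(O[Si](C)(C)C)c1ccc(OC)c(O[Si](C)(C)C(C)(C)C)c1O[Si](C)(C)C(C)(C)C
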